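**Remarks on the chemistry (assumptions)**
- The oxolane is numbered O1–C2–C3–C4–C5 so that C2 carries the aryl group that is cis to the C3 hydroxymethyl group; with this numbering the target is (2S,3S,4R,5S).
- The SMILES of the radical precursor 16 and of the bicycle 17 were derived from that of 19 and checked centre by centre; all shared stereocentres agree, so no correction is needed.
- The lactone is activated for arylation as its diphenyl ketene acetal phosphate 11, not as an enol triflate, because ketene acetal triflates of five-membered lactones are too labile to isolate.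
- 4-(Benzyloxy)-3-methoxybenzaldehyde 4 (the O-benzyl ether of vanillin) is taken as a purchased compound, which saves one benzylation. Toluene replaces benzene in the radical step.

## Structural features

The target 19 is a 2,5-diaryl-3,4-bis(hydroxymethyl)oxolane: one saturated five-membered ring O1–C2–C3–C4–C5 with a 4-hydroxy-3-methoxyphenyl ring on C2 and on C5 and a CH2OH group on C3 and on C4. All four ring carbons are stereocentres in a row, (2S,3S,4R,5S): the C2 aryl, the C3 CH2OH and the C4 CH2OH share one face and the C5 aryl lies on the other, so the molecule has no symmetry although its two halves are constitutionally the same. The fragile groups are the two benzylic C–O bonds of the ring, each para to an oxygenated arene and so prone to acid ionisation and to hydrogenolysis, and the two guaiacol units, which are oxidisable and as phenolates can open the ring through quinone methides. The 4,5-trans pair is the relaxed arrangement and comes easily from a γ-aryl-β-substituted butyrolactone. The real difficulty is the contiguous cis,cis triad C2–C3–C4, which is the less stable arrangement and cannot be reached by equilibration. The key step uses the C4 CH2O oxygen as the anchor of a temporary O–SiMe2–CH2 tether on a C2=C3 enol ether: the tether can bring its carbon only to the face of C3 that is cis to the C4 group, closing a six-membered 1,2-oxasilinane fused to the oxolane, and this new ring then screens one face of C2 so that hydrogen enters from the other. After oxidation of the C–Si bond the tether carbon is the C3 hydroxymethyl carbon.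

## Logic of the disconnections

19 ⇒ 18. The two phenolic O–H bonds are traced back to O–CH2Ph bonds. This keeps acidic, oxidisable phenols out of every earlier intermediate; the gain is in handling, not in skeleton. The forward step must cleave two aryl benzyl ethers without touching the two benzylic C–O bonds of the ring, which calls for neutral hydrogenolysis stopped after two equivalents of hydrogen.

18 ⇒ 17. The C–O bond of the C3 hydroxymethyl group is exchanged for a C–Si bond and the O–H of the C4 hydroxymethyl group for an O–Si bond to the same SiMe2 unit. A C–Si bond can be oxidised to C–OH with retention, so the cis-1,4-diol becomes one six-membered ring and the tether is revealed. The forward step must oxidise a monoalkoxydialkylsilane under conditions mild and basic enough for the benzylic ethers.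

17 ⇒ 16. Two bonds are cut, C3–CH2(Si) and C2–H, which restores a C2=C3 enol ether and a bromomethylsilyl ether. This removes one ring and two stereocentres (C2, C3) and leaves a trans-disubstituted dihydrofuran with only C4 and C5 to control. The forward step must close 6-exo and not 7-endo, deliver carbon cis to the C4 branch, deliver hydrogen to C2 from the opposite face, and cyclise faster than the first radical is reduced.

16 ⇒ 14 + 15. The Si–O bond is cut. The tether is hydrolytically labile and is therefore installed last, from a free primary alcohol and a commercial chlorosilane. The forward step must silylate next to an acid-sensitive aryl enol ether, so only basic conditions are allowed.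

14 ⇒ 13 ⇒ 11 + 12. After formal re-protection of the alcohol, the C(sp2)–aryl bond next to the ring oxygen is cut. This is the natural cross-coupling bond: the second aryl group leaves as a commercial boronic acid and the enol ether carbon becomes an enol phosphate carbon. The forward sequence needs an electrophile stable enough to isolate and an alcohol that stays masked through enolate formation and coupling.

11 ⇒ 10 ⇒ 9 ⇒ 8. The O–P bond, the O–Si bond and the oxidation level of the C4 side chain are taken back: enol phosphate to lactone carbonyl, silyl ether to alcohol, CH2OH to CO2H. The acid is what an aldol–lactonisation delivers directly. The forward steps must reduce an acid in the presence of a lactone and enolise the lactone without touching C4 or C5.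

8 ⇒ 6 ⇒ 3 + 4. The C4–C5 bond (aldol), the lactone O–C(=O) bond and the acyl bond to the auxiliary are cut. Both remaining stereocentres then come from one auxiliary-controlled aldol of a succinate half-ester imide with an aromatic aldehyde. The forward step must enolise the imide and not the ester, give the syn adduct with the correct absolute sense, and lactonise; syn geometry becomes the 4,5-trans lactone.

3 ⇒ 1 + 2. The N–acyl bond is cut to the commercial oxazolidinone and the commercial half-ester acid chloride; the forward step is a routine N-acylation.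

## Other disconnections considered

Alternative 1: The cut is the O1–C5 bond, which leads to the open-chain benzylic alcohol A2 with the C2 carbinol, C3 and C4 in place, C5 as a benzylic CH2 and all four oxygens as pivalates. In the forward key step PhI(OAc)2/I2 under light would turn the C2–OH of A2 into a hypoiodite. The alkoxy radical would abstract the C5 hydrogen through a six-membered transition state, the benzylic radical would be oxidised, and the same oxygen would close the ring to tetrapivalate A1 (Suárez-type hypoiodite reaction).
- In its favour: ring closure is the last skeletal event, no tin is used, the closure should put the C5 aryl trans to the C4 branch (the arrangement the ring prefers), and the end game is one ester cleavage with no hydrogenolysis.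
- Against it here: a benzylic alkoxy radical is prone to β-scission of the C2–C3 bond in competition with hydrogen transfer. The C4 CH2O hydrogens are also in a 1,5-relationship. The hypoiodite reagent can iodinate the oxygenated arenes even as aryl esters. The three contiguous centres of A2 would have to be set in an open chain.
- Structure: the chosen plan sets C4/C5 in one aldol and C2/C3 in the key step under ring and tether control; here three centres are made acyclically and only C5 is set in the key step, by product stability and not by a directing element.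
- Mechanism: both are radical processes; the chosen one forms a C–C bond in a geometrically constrained cyclisation, this one functionalises a C–H bond and depends on the relative rates of hydrogen transfer and fragmentation.
- Step economy: judged similar, because four pivalates must be installed and removed and A2 needs its own stereocontrolled assembly.
- Equal or better: it avoids organotin reagents and a final hydrogenolysis, and its C5 outcome is at least as secure as in the chosen plan.

Alternative 2: The cut is O1–C2, traced through the all-cis lactone A3 to the all-cis cyclobutanone A4, in which the C2 aryl, C3 and C4 sit on one face of a four-membered ring and the two CH2O groups are tied as an acetonide. In the forward key step a Baeyer–Villiger monooxygenase would oxidise one enantiomer of racemic A4, the benzylic carbon migrating with retention to give A3.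
- In its favour: the crowded cis triad is fixed by a small ring before any question of facial selectivity arises, the oxygen insertion is stereoretentive, the enzyme supplies the absolute configuration without an auxiliary, and neither tin nor cryogenic enolate chemistry is needed.
- Against it here: a kinetic resolution cannot deliver more than half of the material. The 2-aryl cyclobutanone can epimerise at its benzylic α-carbon in aqueous buffer, which would erase the feature the ring was meant to fix. Acceptance, regiochemistry and enantiopreference of the enzyme for so bulky a substrate cannot be predicted. After A3 the C5 aryl must still be added and the hemiketal reduced, where hydride is expected to enter anti to the C4 branch and so place the C5 aryl cis to it, the wrong result, while the Lewis acid threatens the acetonide and the benzylic C2 centre.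
- Structure: A3 solves C2/C3/C4 and leaves C5 open; the chosen plan has C4/C5 from the start and closes C2/C3 with a tether, whereas the C5 problem here has no evident controlling element.
- Mechanism: enzymatic oxygen insertion against radical cyclisation, both stereospecific in the key event.
- Step economy: shorter on paper (about eight steps), offset by the resolution ceiling.
- Equal or better: it is shorter, tin-free, and sets the cis triad more directly than the chosen plan.

Alternative 3: The cuts are O1–C2 and C3–C4 at once, giving the vinyl epoxide A6 and the arylidene malonate A7. In the forward key step Pd(PPh3)4 (zerovalent palladium) would ionise A6 to an alkoxide-bearing allyl complex. Oxygen would add to A7 in conjugate fashion and the malonate would then alkylate the allyl terminus to close the oxolane diester A5.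
- In its favour: it is the most convergent plan, with two ring bonds and the ring made in one catalytic step, both partners a few steps from 4, and C5 carried over with retention from the epoxide.
- Against it here: C2 and C4 are set under equilibrating conditions (reversible conjugate addition, allyl isomerisation), so the 2,5-trans/4,5-trans pattern is not assured. The electron-rich aryl epoxide is prone to Meinwald-type rearrangement and to benzylic ionisation. In A5 one ester must be removed and the other left cis to both neighbours, the less stable position, by a kinetic protonation. The vinyl group must be cut to an aldehyde whose α-carbon C4 can epimerise.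
- Structure: the ring and three centres come in one step, but C3, the centre at the heart of the crowded triad, is left to a late protonation; the chosen plan makes C3 its key event.
- Mechanism: polar, catalytic and thermodynamically steered, against radical and kinetically steered by a tether.
- Step economy: about ten steps, slightly shorter than the chosen plan.
- Equal or better: convergence and the number of bonds formed in the key step are clearly better, and no tin is needed.

Key step: step 10

## Route

Step 1
Reactants: 1 (S)-4-benzyl-1,3-oxazolidin-2-one; 2 methyl 4-chloro-4-oxobutanoate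
Product: 3 methyl 4-[(4S)-4-benzyl-2-oxo-1,3-oxazolidin-3-yl]-4-oxobutanoate
Conditions: n-BuLi, THF, −78 °C; then 2, −78 → 0 °C
Reagents that add atoms: none
Why: N-Acylation of the lithiated oxazolidinone by the acid chloride; the methyl ester of 2 is far less electrophilic and is untouched, and the stereocentre of 1 is not involved.

Step 2
Reactants: 3 methyl 4-[(4S)-4-benzyl-2-oxo-1,3-oxazolidin-3-yl]-4-oxobutanoate; 4 4-(benzyloxy)-3-methoxybenzaldehyde
Product: 6 (4S)-4-benzyl-3-{[(2S,3S)-2-[4-(benzyloxy)-3-methoxyphenyl]-5-oxooxolan-3-yl]carbonyl}-1,3-oxazolidin-2-one, via syn-aldol adduct 5 (not isolated)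
Conditions: Bu2BOTf, i-Pr2NEt, CH2Cl2, 0 °C; 4, −78 → 0 °C; pH 7 buffer, MeOH, 30% H2O2, 0 °C; then PPTS (cat.), CH2Cl2, rt
Reagents that add atoms: none
Why: Evans syn-aldol: the boron reagent enolises only the imide (Z-enolate) and the closed chair transition state, with the benzyl group of the auxiliary blocking one enolate face, sets both new centres of 5 (S at the carbinol, S at the α-carbon). The γ-hydroxy ester then lactonises with loss of methanol, and the syn relationship becomes the 4,5-trans lactone that holds C4 and C5 of 19.

Step 3
Reactants: 6 (4S)-4-benzyl-3-{[(2S,3S)-2-[4-(benzyloxy)-3-methoxyphenyl]-5-oxooxolan-3-yl]carbonyl}-1,3-oxazolidin-2-one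
Product: 8 (2S,3S)-2-[4-(benzyloxy)-3-methoxyphenyl]-5-oxooxolane-3-carboxylic acid, via peroxy acid 7 (not isolated)
Conditions: LiOH, 30% H2O2, THF/H2O (3:1), 0 °C; aq. Na2SO3; 1 M HCl to pH 2
Reagents that add atoms: hydrogen peroxide, OO
Why: Hydroperoxide attacks the exocyclic imide carbonyl (standard peroxide cleavage of N-acyloxazolidinones), sulfite reduces the peroxy acid 7, and acidification recloses any lactone opened by hydroxide to the only possible γ-lactone, the trans isomer. The α-centre is not enolised at 0 °C, and 1 is recovered.

Step 4
Reactants: 8 (2S,3S)-2-[4-(benzyloxy)-3-methoxyphenyl]-5-oxooxolane-3-carboxylic acid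
Product: 9 (4R,5S)-5-[4-(benzyloxy)-3-methoxyphenyl]-4-(hydroxymethyl)oxolan-2-one
Conditions: BH3·SMe2, THF, 0 °C → rt; MeOH
Reagents that add atoms: none
Why: Borane reduces a carboxylic acid through its acyloxyborane much faster than a lactone, a standard chemoselective reduction of lactone acids; no stereocentre is touched (the descriptor at C4 changes only because the substituent priorities change).

Step 5
Reactants: 9 (4R,5S)-5-[4-(benzyloxy)-3-methoxyphenyl]-4-(hydroxymethyl)oxolan-2-one
Product: 10 (4R,5S)-5-[4-(benzyloxy)-3-methoxyphenyl]-4-({[tert-butyl(dimethyl)silyl]oxy}methyl)oxolan-2-one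
Conditions: TBSCl, imidazole, CH2Cl2, 0 °C → rt
Reagents that add atoms: tert-butyl(chloro)dimethylsilane, CC(C)(C)[Si](C)(C)Cl
Why: Silylation of the primary alcohol under mild imidazole buffering, done promptly because free 9 could translactonise under stronger base. The silyl ether masks the oxygen during enolate chemistry and cross-coupling.

Step 6
Reactants: 10 (4R,5S)-5-[4-(benzyloxy)-3-methoxyphenyl]-4-({[tert-butyl(dimethyl)silyl]oxy}methyl)oxolan-2-one
Product: 11 (4R,5S)-5-[4-(benzyloxy)-3-methoxyphenyl]-4-({[tert-butyl(dimethyl)silyl]oxy}methyl)-4,5-dihydrofuran-2-yl diphenyl phosphate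
Conditions: (PhO)2P(O)Cl, DMPU, THF, −78 °C; KN(SiMe3)2 added last, −78 °C
Reagents that add atoms: diphenyl phosphorochloridate, O=P(Cl)(Oc1ccccc1)Oc1ccccc1
Why: O-Phosphorylation of the potassium lactone enolate gives the cyclic ketene acetal phosphate, a known way to turn lactones into cross-coupling electrophiles; adding the base last traps the enolate before it can condense with unreacted lactone. C4 carries no leaving group and C4 and C5 are not enolisable, so both stereocentres are safe.

Step 7
Reactants: 11 (4R,5S)-5-[4-(benzyloxy)-3-methoxyphenyl]-4-({[tert-butyl(dimethyl)silyl]oxy}methyl)-4,5-dihydrofuran-2-yl diphenyl phosphate; 12 [4-(benzyloxy)-3-methoxyphenyl]boronic acid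
Product: 13 {[(2S,3R)-2,5-bis[4-(benzyloxy)-3-methoxyphenyl]-2,3-dihydrofuran-3-yl]methoxy}(tert-butyl)dimethylsilane
Conditions: Pd(PPh3)4 (5 mol%), 2 M aq. Na2CO3, DME, 70 °C
Reagents that add atoms: none
Why: Suzuki–Miyaura coupling of an enol phosphate: zerovalent palladium inserts into the C–O(P) bond, the boronate transmetallates and reductive elimination forms the C–aryl bond; no stereocentre is involved. The product is a base-stable but acid-labile aryl enol ether, so work-up and chromatography are kept basic (Et3N-treated silica).

Step 8
Reactants: 13 {[(2S,3R)-2,5-bis[4-(benzyloxy)-3-methoxyphenyl]-2,3-dihydrofuran-3-yl]methoxy}(tert-butyl)dimethylsilane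
Product: 14 [(2S,3R)-2,5-bis[4-(benzyloxy)-3-methoxyphenyl]-2,3-dihydrofuran-3-yl]methanol
Conditions: Bu4NF, THF, 0 °C → rt
Reagents that add atoms: none
Why: Fluoride cleaves the primary Si–O bond under basic conditions that the enol ether and the benzyl ethers tolerate. The alcohol is carried on without contact with acid, which would add the hydroxyl across the enol ether.

Step 9
Reactants: 14 [(2S,3R)-2,5-bis[4-(benzyloxy)-3-methoxyphenyl]-2,3-dihydrofuran-3-yl]methanol; 15 (bromomethyl)chlorodimethylsilane
Product: 16 {[(2S,3R)-2,5-bis[4-(benzyloxy)-3-methoxyphenyl]-2,3-dihydrofuran-3-yl]methoxy}(bromomethyl)dimethylsilane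
Conditions: Et3N, DMAP (cat.), CH2Cl2, 0 °C
Reagents that add atoms: none
Why: Silylation of the primary alcohol by the chlorosilane under amine base installs the radical tether. The bromomethylsilyl ether is hydrolytically labile and is used directly after filtration and evaporation.

Step 10
Reactants: 16 {[(2S,3R)-2,5-bis[4-(benzyloxy)-3-methoxyphenyl]-2,3-dihydrofuran-3-yl]methoxy}(bromomethyl)dimethylsilane
Product: 17 (1R,6R,7S,9S)-7,9-bis[4-(benzyloxy)-3-methoxyphenyl]-4,4-dimethyl-3,8-dioxa-4-silabicyclo[4.3.0]nonane (cis-fused 1,2-oxasilinane–oxolane; C2 aryl, C3 CH2Si and C4 CH2O on one face, C5 aryl on the other)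
Conditions: Bu3SnH (syringe pump, 6 h), AIBN (cat.), PhMe (0.01 M), 85 °C
Reagents that add atoms: none
Why: Bu3Sn• (AIBN initiation) abstracts bromine from 16, the α-silylmethyl radical adds to C3 of the enol ether, and the C2 radical so formed takes hydrogen from Bu3SnH, which returns Bu3Sn• to the chain. The closest known reaction type is the Nishiyama–Stork cyclisation of (bromomethyl)dimethylsilyl ethers, here on a homoallylic ether. The one ring closed, the 1,2-oxasilinane, forms 6-exo-trig: radical carbon, Si, O, CH2, C4 and C3 are in the ring and C2 stays outside. The regioselectivity needed (6-exo, not 7-endo) is secured by the substrate, because C2 is fully substituted and only attack at C3 leaves a benzylic, oxygen-stabilised radical. C3 is set by the tether: anchored on the C4 CH2O group, the short chain reaches only the face of the dihydrofuran that bears this group, so the ring fusion is cis and the new CH2 is cis to the C4 carbon. C2 is set by the bicycle just formed: the planar benzylic radical is screened on its concave face by the neighbouring C3 branch, so Bu3SnH delivers hydrogen from the convex face and the aryl group stays cis to C3. Cyclisation must outrun direct reduction of the first radical, which high dilution and slow addition of Bu3SnH secure. Benzyl ethers, arenes and the C4 and C5 centres are untouched by tin radicals.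

Step 11
Reactants: 17 (1R,6R,7S,9S)-7,9-bis[4-(benzyloxy)-3-methoxyphenyl]-4,4-dimethyl-3,8-dioxa-4-silabicyclo[4.3.0]nonane
Product: 18 [(2S,3S,4R,5S)-2,5-bis[4-(benzyloxy)-3-methoxyphenyl]-4-(hydroxymethyl)oxolan-3-yl]methanol
Conditions: KF, KHCO3, 30% H2O2, THF/MeOH (1:1), rt → 45 °C
Reagents that add atoms: hydrogen peroxide, OO
Why: Tamao oxidation: fluoride activates silicon, hydroperoxide adds, the CH2 group migrates from Si to O with retention and the Si–O bonds are then hydrolysed. The former Si–CH2 carbon becomes the C3 CH2OH and the tether oxygen stays as the C4 CH2OH; the bicarbonate medium leaves the benzylic ethers and all four stereocentres untouched.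

Step 12
Reactants: 18 [(2S,3S,4R,5S)-2,5-bis[4-(benzyloxy)-3-methoxyphenyl]-4-(hydroxymethyl)oxolan-3-yl]methanol
Product: 19 [(2S,3S,4R,5S)-2,5-bis(4-hydroxy-3-methoxyphenyl)-4-(hydroxymethyl)oxolan-3-yl]methanol
Conditions: H2 (1 atm), 10% Pd/C, EtOAc/EtOH (1:1), rt
Reagents that add atoms: none
Why: Hydrogenolysis of the two aryl benzyl ethers in neutral solvent; cleavage of a phenol benzyl ether is much faster than cleavage of the dialkyl benzylic C–O bonds of the oxolane, so the reaction is stopped after uptake of two equivalents of hydrogen. No stereocentre is affected.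

## Compound list

1 | (S)-4-benzyl-1,3-oxazolidin-2-one | O=C1OC[C@H](Cc2ccccc2)N1 | starting material
2 | methyl 4-chloro-4-oxobutanoate | COC(=O)CCC(Cl)=O | starting material
3 | methyl 4-[(4S)-4-benzyl-2-oxo-1,3-oxazolidin-3-yl]-4-oxobutanoate | COC(=O)CCC(=O)N1[C@@H](Cc2ccccc2)COC1=O | intermediate
4 | 4-(benzyloxy)-3-methoxybenzaldehyde | COc1cc(C=O)ccc1OCc1ccccc1 | starting material
5 | syn-aldol adduct, methyl (3S)-3-{(S)-[4-(benzyloxy)-3-methoxyphenyl](hydroxy)methyl}-4-[(4S)-4-benzyl-2-oxo-1,3-oxazolidin-3-yl]-4-oxobutanoate (not isolated) | O[C@H](c1ccc(OCc2ccccc2)c(OC)c1)[C@@H](C(=O)N1[C@@H](Cc2ccccc2)COC1=O)CC(=O)OC | intermediate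
6 | (4S)-4-benzyl-3-{[(2S,3S)-2-[4-(benzyloxy)-3-methoxyphenyl]-5-oxooxolan-3-yl]carbonyl}-1,3-oxazolidin-2-one | O=C1O[C@H](c2ccc(OCc3ccccc3)c(OC)c2)[C@@H](C(=O)N2[C@@H](Cc3ccccc3)COC2=O)C1 | intermediate
7 | peroxy acid, (2S,3S)-2-[4-(benzyloxy)-3-methoxyphenyl]-5-oxooxolane-3-carboperoxoic acid (not isolated) | O=C1O[C@H](c2ccc(OCc3ccccc3)c(OC)c2)[C@@H](C(=O)OO)C1 | intermediate
8 | (2S,3S)-2-[4-(benzyloxy)-3-methoxyphenyl]-5-oxooxolane-3-carboxylic acid | O=C1O[C@H](c2ccc(OCc3ccccc3)c(OC)c2)[C@@H](C(=O)O)C1 | intermediate
9 | (4R,5S)-5-[4-(benzyloxy)-3-methoxyphenyl]-4-(hydroxymethyl)oxolan-2-one | O=C1O[C@H](c2ccc(OCc3ccccc3)c(OC)c2)[C@@H](CO)C1 | intermediate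
10 | (4R,5S)-5-[4-(benzyloxy)-3-methoxyphenyl]-4-({[tert-butyl(dimethyl)silyl]oxy}methyl)oxolan-2-one | O=C1O[C@H](c2ccc(OCc3ccccc3)c(OC)c2)[C@@H](CO[Si](C)(C)C(C)(C)C)C1 | intermediate
11 | (4R,5S)-5-[4-(benzyloxy)-3-methoxyphenyl]-4-({[tert-butyl(dimethyl)silyl]oxy}methyl)-4,5-dihydrofuran-2-yl diphenyl phosphate | O=P(Oc1ccccc1)(Oc1ccccc1)OC1=C[C@H](CO[Si](C)(C)C(C)(C)C)[C@@H](c2ccc(OCc3ccccc3)c(OC)c2)O1 | intermediate
12 | [4-(benzyloxy)-3-methoxyphenyl]boronic acid | COc1cc(B(O)O)ccc1OCc1ccccc1 | starting material
13 | {[(2S,3R)-2,5-bis[4-(benzyloxy)-3-methoxyphenyl]-2,3-dihydrofuran-3-yl]methoxy}(tert-butyl)dimethylsilane | COc1cc(C=2O[C@H](c3ccc(OCc4ccccc4)c(OC)c3)[C@@H](CO[Si](C)(C)C(C)(C)C)C=2)ccc1OCc1ccccc1 | intermediate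
14 | [(2S,3R)-2,5-bis[4-(benzyloxy)-3-methoxyphenyl]-2,3-dihydrofuran-3-yl]methanol | COc1cc(C=2O[C@H](c3ccc(OCc4ccccc4)c(OC)c3)[C@@H](CO)C=2)ccc1OCc1ccccc1 | intermediate
15 | (bromomethyl)chlorodimethylsilane | C[Si](C)(Cl)CBr | starting material
16 | {[(2S,3R)-2,5-bis[4-(benzyloxy)-3-methoxyphenyl]-2,3-dihydrofuran-3-yl]methoxy}(bromomethyl)dimethylsilane | COc1cc(C=2O[C@H](c3ccc(OCc4ccccc4)c(OC)c3)[C@@H](CO[Si](C)(C)CBr)C=2)ccc1OCc1ccccc1 | intermediate
17 | (1R,6R,7S,9S)-7,9-bis[4-(benzyloxy)-3-methoxyphenyl]-4,4-dimethyl-3,8-dioxa-4-silabicyclo[4.3.0]nonane | COc1cc([C@H]2O[C@H](c3ccc(OCc4ccccc4)c(OC)c3)[C@@H](CO[Si](C)(C)C3)[C@H]23)ccc1OCc1ccccc1 | intermediate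
18 | [(2S,3S,4R,5S)-2,5-bis[4-(benzyloxy)-3-methoxyphenyl]-4-(hydroxymethyl)oxolan-3-yl]methanol | COc1cc([C@H]2O[C@H](c3ccc(OCc4ccccc4)c(OC)c3)[C@@H](CO)[C@H]2CO)ccc1OCc1ccccc1 | intermediate
19 | [(2S,3S,4R,5S)-2,5-bis(4-hydroxy-3-methoxyphenyl)-4-(hydroxymethyl)oxolan-3-yl]methanol (CNP0286218.1) | COc1cc([C@H]2O[C@H](c3ccc(O)c(OC)c3)[C@@H](CO)[C@H]2CO)ccc1O | target

## Step count and least certain steps

Total step count: 12. Longest linear sequence: 12 steps (1 → 3 → 6 → 8 → 9 → 10 → 11 → 13 → 14 → 16 → 17 → 18 → 19); 2, 4, 12 and 15 enter as purchased compounds.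

**Step 10 (key step).**
- What may go wrong: hydrogen transfer to the silylmethyl radical before ring closure, because a 6-exo closure is slower than the usual 5-exo case; intramolecular hydrogen transfer from the allylic C4–H or the benzylic C5–H to that radical; and incomplete facial selectivity of the hydrogen transfer at C2, because the C5 aryl group sits on the convex face in a 1,3-relationship to C2.
- Fallback (sets out from 10, rejoins at 19; C3 and C2 are set by polar chemistry instead of the tether): the lithium enolate of 10 (LiN(i-Pr)2, THF, −78 °C) should be alkylated by benzyl chloromethyl ether anti to the C4 branch to give the 3,4-trans lactone F1. Re-enolisation (KN(SiMe3)2, −78 °C) and kinetic protonation by 2,6-di-tert-butyl-4-methylphenol from the face away from the C4 branch should give the 3,4-cis lactone F2. Addition of 4-(benzyloxy)-3-methoxyphenyllithium F3 (from 1-(benzyloxy)-4-bromo-2-methoxybenzene and n-BuLi, THF, −78 °C) should stop at the hemiketal F4. Et3SiH/BF3·OEt2 (CH2Cl2, −78 °C) should reduce the oxocarbenium ion with hydride entering anti to the C3 branch, leaving the C2 aryl cis to it in the oxolane F5. Bu4NF removes the silyl group to give the alcohol F6, and hydrogenolysis (H2, 10% Pd/C) of its three benzyl ethers gives 19.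

**Step 6 (with its consequence for step 7).**
- What may go wrong: loss of the five-membered ketene acetal phosphate by hydrolysis on work-up, C-phosphorylation or self-condensation of the lactone enolate, and slow insertion of palladium into the electron-rich C–O bond in the coupling that follows.
- Fallback (sets out from 10, rejoins at 13, bypasses steps 6 and 7): the aryl group is added as a nucleophile. Addition of 4-(benzyloxy)-3-methoxyphenyllithium F7 (same preparation as above) to 10 at −78 °C should give the hemiketal F8, and dehydration with MsCl/Et3N (CH2Cl2, 0 °C → rt) towards conjugation with the aryl ring should give 13.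

**Step 2.**
- What may go wrong: partial enolisation of the ester beside the imide, retro-aldol of the electron-rich benzylic aldolate on warming, and incomplete lactonisation; the lactone alcohol formed two steps later can also translactonise.
- Fallback (sets out from 1 and 4, rejoins at 10; the ester that must lactonise is replaced by an allyl group, and the free hydroxymethyl lactone is never formed): 1 is acylated with pent-4-enoyl chloride (n-BuLi, THF, −78 °C) to the imide F9. The same Bu2BOTf syn-aldol with 4 should give the adduct F10. LiBH4 (Et2O, 1 equiv H2O, 0 °C) removes the auxiliary reductively to give the diol F11. Selective silylation of the primary hydroxyl (TBSCl, imidazole, CH2Cl2, 0 °C) gives F12. OsO4 (cat.)/NaIO4 with 2,6-lutidine in dioxane/H2O cleaves the alkene to an aldehyde that closes to the lactol F13, and TEMPO/PhI(OAc)2 (CH2Cl2, rt) oxidises the lactol to 10.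

**Step 12.**
- What may go wrong: over-reduction, that is hydrogenolysis of a benzylic C–O bond of the oxolane once the para-phenol is free.
- Fallback (sets out from 18, rejoins at 19, no new compound): electron-transfer debenzylation with LiC10H8 (lithium naphthalenide) in THF at −78 °C, titrated to a persistent green colour and quenched with aq. NH4Cl. The unsubstituted phenyl ring of the benzyl ether accepts the electron and expels a phenoxide, whereas the electron-rich ring ethers are harder to reduce and would have to expel an alkoxide.

## Further compounds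

F1 | step 10 | (3R,4R,5S)-3-[(benzyloxy)methyl]-5-[4-(benzyloxy)-3-methoxyphenyl]-4-({[tert-butyl(dimethyl)silyl]oxy}methyl)oxolan-2-one | O=C1O[C@H](c2ccc(OCc3ccccc3)c(OC)c2)[C@@H](CO[Si](C)(C)C(C)(C)C)[C@@H]1COCc1ccccc1
F2 | step 10 | (3S,4R,5S)-3-[(benzyloxy)methyl]-5-[4-(benzyloxy)-3-methoxyphenyl]-4-({[tert-butyl(dimethyl)silyl]oxy}methyl)oxolan-2-one | O=C1O[C@H](c2ccc(OCc3ccccc3)c(OC)c2)[C@@H](CO[Si](C)(C)C(C)(C)C)[C@H]1COCc1ccccc1
F3 | step 10 | [4-(benzyloxy)-3-methoxyphenyl]lithium | [Li]c1ccc(OCc2ccccc2)c(OC)c1
F4 | step 10 | (3S,4R,5S)-3-[(benzyloxy)methyl]-2,5-bis[4-(benzyloxy)-3-methoxyphenyl]-4-({[tert-butyl(dimethyl)silyl]oxy}methyl)oxolan-2-ol (both C2 anomers) | COc1cc(C2(O)O[C@H](c3ccc(OCc4ccccc4)c(OC)c3)[C@@H](CO[Si](C)(C)C(C)(C)C)[C@H]2COCc2ccccc2)ccc1OCc1ccccc1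
F5 | step 10 | {[(2S,3R,4S,5S)-4-[(benzyloxy)methyl]-2,5-bis[4-(benzyloxy)-3-methoxyphenyl]oxolan-3-yl]methoxy}(tert-butyl)dimethylsilane (silyloxymethyl on the carbon next to the trans aryl, benzyloxymethyl next to the cis aryl) | COc1cc([C@H]2O[C@H](c3ccc(OCc4ccccc4)c(OC)c3)[C@@H](CO[Si](C)(C)C(C)(C)C)[C@H]2COCc2ccccc2)ccc1OCc1ccccc1
F6 | step 10 | [(2S,3S,4R,5S)-3-[(benzyloxy)methyl]-2,5-bis[4-(benzyloxy)-3-methoxyphenyl]oxolan-4-yl]methanol | COc1cc([C@H]2O[C@H](c3ccc(OCc4ccccc4)c(OC)c3)[C@@H](CO)[C@H]2COCc2ccccc2)ccc1OCc1ccccc1
F7 | step 6 | [4-(benzyloxy)-3-methoxyphenyl]lithium | [Li]c1ccc(OCc2ccccc2)c(OC)c1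
F8 | step 6 | (4R,5S)-2,5-bis[4-(benzyloxy)-3-methoxyphenyl]-4-({[tert-butyl(dimethyl)silyl]oxy}methyl)oxolan-2-ol (both C2 anomers) | COc1cc(C2(O)O[C@H](c3ccc(OCc4ccccc4)c(OC)c3)[C@@H](CO[Si](C)(C)C(C)(C)C)C2)ccc1OCc1ccccc1
F9 | step 2 | (4S)-4-benzyl-3-(pent-4-enoyl)-1,3-oxazolidin-2-one | C=CCCC(=O)N1[C@@H](Cc2ccccc2)COC1=O
F10 | step 2 | (4S)-4-benzyl-3-[(2S)-2-{(S)-[4-(benzyloxy)-3-methoxyphenyl](hydroxy)methyl}pent-4-enoyl]-1,3-oxazolidin-2-one | O[C@H](c1ccc(OCc2ccccc2)c(OC)c1)[C@@H](C(=O)N1[C@@H](Cc2ccccc2)COC1=O)CC=C
F11 | step 2 | (1S,2R)-1-[4-(benzyloxy)-3-methoxyphenyl]-2-(prop-2-en-1-yl)propane-1,3-diol | O[C@H](c1ccc(OCc2ccccc2)c(OC)c1)[C@@H](CO)CC=C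
F12 | step 2 | (1S,2R)-1-[4-(benzyloxy)-3-methoxyphenyl]-2-({[tert-butyl(dimethyl)silyl]oxy}methyl)pent-4-en-1-ol | O[C@H](c1ccc(OCc2ccccc2)c(OC)c1)[C@@H](CO[Si](C)(C)C(C)(C)C)CC=C
F13 | step 2 | (4R,5S)-5-[4-(benzyloxy)-3-methoxyphenyl]-4-({[tert-butyl(dimethyl)silyl]oxy}methyl)oxolan-2-ol (both C2 anomers) | OC1O[C@H](c2ccc(OCc3ccccc3)c(OC)c2)[C@@H](CO[Si](C)(C)C(C)(C)C)C1
F0 | step 12 | none | none
A1 | alternative 1 | [(2S,3S,4R,5S)-2,5-bis[3-methoxy-4-(pivaloyloxy)phenyl]oxolane-3,4-diyl]bis(methylene) dipivalate (tetrapivalate of 19) | COc1cc([C@H]2O[C@H](c3ccc(OC(=O)C(C)(C)C)c(OC)c3)[C@@H](COC(=O)C(C)(C)C)[C@H]2COC(=O)C(C)(C)C)ccc1OC(=O)C(C)(C)C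
A2 | alternative 1 | (1S,2S,3R)-1,4-bis[3-methoxy-4-(pivaloyloxy)phenyl]-2,3-bis[(pivaloyloxy)methyl]butan-1-ol | COc1cc([C@@H](O)[C@H](COC(=O)C(C)(C)C)[C@H](COC(=O)C(C)(C)C)Cc2ccc(OC(=O)C(C)(C)C)c(OC)c2)ccc1OC(=O)C(C)(C)C
A3 | alternative 2 | all-cis 8-[4-(benzyloxy)-3-methoxyphenyl]-4,4-dimethyl-3,5,9-trioxabicyclo[5.3.0]decan-10-one (enantiomer as drawn) | COc1cc([C@H]2OC(=O)[C@@H](COC(C)(C)OC3)[C@H]23)ccc1OCc1ccccc1
A4 | alternative 2 | all-cis 8-[4-(benzyloxy)-3-methoxyphenyl]-4,4-dimethyl-3,5-dioxabicyclo[5.2.0]nonan-9-one (reacting enantiomer as drawn) | COc1cc([C@H]2C(=O)[C@@H](COC(C)(C)OC3)[C@H]23)ccc1OCc1ccccc1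
A5 | alternative 3 | dimethyl (2R,4S,5S)-2,5-bis[4-(benzyloxy)-3-methoxyphenyl]-4-ethenyloxolane-3,3-dicarboxylate | COc1cc([C@H]2O[C@H](c3ccc(OCc4ccccc4)c(OC)c3)[C@@H](C=C)C2(C(=O)OC)C(=O)OC)ccc1OCc1ccccc1
A6 | alternative 3 | (2R,3R)-2-[4-(benzyloxy)-3-methoxyphenyl]-3-ethenyloxirane | C=C[C@H]1O[C@@H]1c1ccc(OCc2ccccc2)c(OC)c1
A7 | alternative 3 | dimethyl 2-{[4-(benzyloxy)-3-methoxyphenyl]methylidene}propanedioate | COC(=O)C(=Cc1ccc(OCc2ccccc2)c(OC)c1)C(=O)OC
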